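**Retrosynthetic overview**

1. Ring atoms carry the locants of the target name: C1 (C=O), C2=C3, C4 (OMe), C5H2, C6 (quaternary). The last steps are desilylation, O-methylation at C4 and a reagent-controlled reduction of the C4 ketone of ene-dione 15.
2. The only ring is closed in a Dötz–Wulff cyclohexadienone annulation of alkenyl(methoxy)carbene chromium complex 11 with acetylene. It forms C3–C4 and C1–C6 (and C1–C2) in one operation: C4 is the carbene carbon, C1=O is a CO ligand, C2/C3 are acetylene.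
3. Enabling feature: C1=O and the oxygenated C4 are 1,4 (para) on the six-membered ring, which is the oxygen pattern a carbene/alkyne/CO annulation lays down. The quaternary C6 next to C1 blocks aromatisation, so the annulation stops at the cyclohexadienone, and the exocyclic CH(Me) stereocentre steers the C1–C6 closure.
4. Carbene 11 comes from alkyne 6 (acetylide/Cr(CO)6/MeOTf, then copper-mediated allyl Michael addition). Alkyne 6 comes from veratraldehyde by asymmetric (Z)-crotylboration, silylation, alkene cleavage and Ohira–Bestmann homologation.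

Key step: step 7

Assumption: the target is taken as the open γ-hydroxy ketone drawn, although it may equilibrate with its five-membered hemiketal.

**Route**

Step 1
Reactants: 1 3,4-dimethoxybenzaldehyde; 2 (Z)-crotylboronic acid pinacol ester
Product: 3 (1S,2R)-1-(3,4-dimethoxyphenyl)-2-methylbut-3-en-1-ol
Conditions: (S)-TRIP (5 mol %), toluene, −30 °C; aq. NaHCO3 work-up
Reagents that add atoms: none
Why: Chiral phosphoric acid-catalysed crotylboration through a closed chair transition state should give the syn isomer from the Z-boronate, and the catalyst should set the 1S carbinol centre.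

Step 2
Reactants: 3 (1S,2R)-1-(3,4-dimethoxyphenyl)-2-methylbut-3-en-1-ol
Product: 4 tert-butyl{[(1S,2R)-1-(3,4-dimethoxyphenyl)-2-methylbut-3-en-1-yl]oxy}dimethylsilane
Conditions: TBSOTf, 2,6-lutidine, CH2Cl2, 0 °C
Reagents that add atoms: tert-butyldimethylsilyl triflate, CC(C)(C)[Si](C)(C)OS(=O)(=O)C(F)(F)F
Why: Silyl ether formation protects the acid-labile electron-rich benzylic alcohol for the organometallic steps; no stereocentre is touched.

Step 3
Reactants: 4 tert-butyl{[(1S,2R)-1-(3,4-dimethoxyphenyl)-2-methylbut-3-en-1-yl]oxy}dimethylsilane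
Product: 5 (2S,3S)-3-[(tert-butyldimethylsilyl)oxy]-3-(3,4-dimethoxyphenyl)-2-methylpropanal
Conditions: OsO4 (2 mol %), NaIO4, 2,6-lutidine, dioxane/H2O, rt
Reagents that add atoms: sodium periodate, [Na+].[O-]I(=O)(=O)=O
Why: Lemieux–Johnson cleavage of the terminal alkene should spare the dimethoxyarene (unlike ozone), and the buffered medium should keep the α-stereocentre intact.

Step 4
Reactants: 5 (2S,3S)-3-[(tert-butyldimethylsilyl)oxy]-3-(3,4-dimethoxyphenyl)-2-methylpropanal
Product: 6 tert-butyl{[(1S,2R)-1-(3,4-dimethoxyphenyl)-2-methylbut-3-yn-1-yl]oxy}dimethylsilane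
Conditions: dimethyl (1-diazo-2-oxopropyl)phosphonate, K2CO3, MeOH, 0 °C to rt
Reagents that add atoms: dimethyl (1-diazo-2-oxopropyl)phosphonate, COP(=O)(OC)C(=[N+]=[N-])C(C)=O
Why: Ohira–Bestmann (Seyferth–Gilbert) homologation converts the aldehyde into the terminal alkyne under conditions mild enough for the α-branched, β-silyloxy aldehyde.

Step 5
Reactants: 6 tert-butyl{[(1S,2R)-1-(3,4-dimethoxyphenyl)-2-methylbut-3-yn-1-yl]oxy}dimethylsilane
Product: 9 pentacarbonyl{(4R,5S)-5-[(tert-butyldimethylsilyl)oxy]-5-(3,4-dimethoxyphenyl)-1-methoxy-4-methylpent-2-yn-1-ylidene}chromium(0), via lithium acetylide 7 (not isolated), via lithium acylchromate 8 (not isolated)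
Conditions: n-BuLi, THF, −78 °C; Cr(CO)6, −78 to 0 °C; MeOTf, CH2Cl2, −40 to 0 °C
Reagents that add atoms: hexacarbonylchromium, O=C=[Cr](=C=O)(=C=O)(=C=O)(=C=O)=C=O; methyl triflate, COS(=O)(=O)C(F)(F)F
Why: Fischer carbene synthesis: the acetylide adds to a CO ligand and the acylchromate is O-methylated, so this CO carbon becomes ring C4 with its methoxy group already in place.

Step 6
Reactants: 9 pentacarbonyl{(4R,5S)-5-[(tert-butyldimethylsilyl)oxy]-5-(3,4-dimethoxyphenyl)-1-methoxy-4-methylpent-2-yn-1-ylidene}chromium(0)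
Product: 11 pentacarbonyl{(2Z,4R,5S)-3-allyl-5-[(tert-butyldimethylsilyl)oxy]-5-(3,4-dimethoxyphenyl)-1-methoxy-4-methylpent-2-en-1-ylidene}chromium(0), via C-magnesiated Michael adduct 10 (not isolated)
Conditions: allylmagnesium bromide (1.2 equiv), CuBr·SMe2 (10 mol %), THF, −78 °C; AcOH, −78 °C
Reagents that add atoms: allylmagnesium bromide, C=CC[Mg]Br
Why: Copper-mediated Michael addition of a carbon nucleophile to the strongly electrophilic (1-alkynyl)carbene complex, with low-temperature protonation of the metalated adduct from the side of the smaller allyl group, should give the Z isomer in which the carbene carbon is cis to the branched chain.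

Step 7
Reactants: 11 pentacarbonyl{(2Z,4R,5S)-3-allyl-5-[(tert-butyldimethylsilyl)oxy]-5-(3,4-dimethoxyphenyl)-1-methoxy-4-methylpent-2-en-1-ylidene}chromium(0); 12 acetylene
Product: 15 (5S)-5-allyl-5-{(1R,2S)-2-[(tert-butyldimethylsilyl)oxy]-2-(3,4-dimethoxyphenyl)-1-methylethyl}cyclohex-2-ene-1,4-dione, via chromium-bound dienylketene 13 (not isolated), via methoxycyclohexadienone 14 (not isolated)
Conditions: acetylene (1 atm, slow feed), THF, 50 °C; then air, 0.5 M aq. HCl/THF, 0 °C
Reagents that add atoms: water, O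
Why: Acetylene inserts into the Cr=C bond (forming C3–C4), a CO ligand inserts to give dienylketene 13 (C1–C2), and a 6π disrotatory electrocyclisation of 13 closes the ring by forming C1–C6; mild acid then hydrolyses the dienol ether of 14 to ene-dione 15. The closest known reaction is the Wulff cyclohexadienone annulation of β,β-disubstituted alkenyl(alkoxy)carbene chromium complexes with alkynes. The single ring is closed by the electrocyclisation, not by a polar exo/endo attack, and because C6 becomes quaternary the product cannot tautomerise to a phenol. C6 is the only new stereocentre: in the Z complex, allylic 1,3-strain against the carbene/ketene arm should hold the C–H of the adjacent CH(Me) centre in the plane pointing at that arm, so methyl and the bulky CH(OTBS)Ar group flank the two faces and the ketene carbon should bond anti to CH(OTBS)Ar, giving 6R in 14 (5S in 15, 6S in the target). The step needs CO insertion to win over cyclopentannulation (favoured for chromium in THF), single alkyne insertion (slow feed of acetylene) and no intramolecular cyclopropanation of the allyl group (the Z geometry holds the allyl group trans to the carbene carbon). Regiochemistry of alkyne insertion is not an issue because acetylene is symmetric.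

Step 8
Reactants: 15 (5S)-5-allyl-5-{(1R,2S)-2-[(tert-butyldimethylsilyl)oxy]-2-(3,4-dimethoxyphenyl)-1-methylethyl}cyclohex-2-ene-1,4-dione
Product: 16 (4S,6S)-6-allyl-6-{(1R,2S)-2-[(tert-butyldimethylsilyl)oxy]-2-(3,4-dimethoxyphenyl)-1-methylethyl}-4-hydroxycyclohex-2-en-1-one
Conditions: (R)-Me-CBS (20 mol %), catecholborane, toluene, −78 °C; aq. NaOH work-up
Reagents that add atoms: none
Why: Corey–Bakshi–Shibata reduction should take the less hindered carbonyl (flanked by CH2 and CH=, not by the quaternary carbon) and, with the vinyl arm as the large group, deliver hydride under catalyst control to set 4S; catecholborane at −78 °C should not hydroborate the allyl group or reduce the s-trans enone conjugatively.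

Step 9
Reactants: 16 (4S,6S)-6-allyl-6-{(1R,2S)-2-[(tert-butyldimethylsilyl)oxy]-2-(3,4-dimethoxyphenyl)-1-methylethyl}-4-hydroxycyclohex-2-en-1-one
Product: 17 (4S,6S)-6-allyl-6-{(1R,2S)-2-[(tert-butyldimethylsilyl)oxy]-2-(3,4-dimethoxyphenyl)-1-methylethyl}-4-methoxycyclohex-2-en-1-one
Conditions: MeI, Ag2O, 4 Å MS, CH2Cl2, rt, dark
Reagents that add atoms: iodomethane, CI
Why: Purdie methylation under non-basic conditions etherifies the only free hydroxyl with retention and avoids γ-deprotonation of the enone.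

Step 10
Reactants: 17 (4S,6S)-6-allyl-6-{(1R,2S)-2-[(tert-butyldimethylsilyl)oxy]-2-(3,4-dimethoxyphenyl)-1-methylethyl}-4-methoxycyclohex-2-en-1-one
Product: 18 (4S,6S)-6-allyl-6-[(1R,2S)-2-(3,4-dimethoxyphenyl)-2-hydroxy-1-methylethyl]-4-methoxycyclohex-2-en-1-one
Conditions: TBAF, AcOH, THF, 0 °C to rt
Reagents that add atoms: none
Why: Buffered fluoride desilylation frees the benzylic alcohol without acid (which would ionise the benzylic C–O bond) and without strong base (which could epimerise C4 through the dienolate).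

**Compound list**

1 | 3,4-dimethoxybenzaldehyde | COc1ccc(C=O)cc1OC | starting material
2 | (Z)-crotylboronic acid pinacol ester | C/C=C\CB1OC(C)(C)C(C)(C)O1 | starting material
3 | (1S,2R)-1-(3,4-dimethoxyphenyl)-2-methylbut-3-en-1-ol | C=C[C@@H](C)[C@H](O)c1ccc(OC)c(OC)c1 | intermediate
4 | tert-butyl{[(1S,2R)-1-(3,4-dimethoxyphenyl)-2-methylbut-3-en-1-yl]oxy}dimethylsilane | C=C[C@@H](C)[C@H](O[Si](C)(C)C(C)(C)C)c1ccc(OC)c(OC)c1 | intermediate
5 | (2S,3S)-3-[(tert-butyldimethylsilyl)oxy]-3-(3,4-dimethoxyphenyl)-2-methylpropanal | O=C[C@@H](C)[C@H](O[Si](C)(C)C(C)(C)C)c1ccc(OC)c(OC)c1 | intermediate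
6 | tert-butyl{[(1S,2R)-1-(3,4-dimethoxyphenyl)-2-methylbut-3-yn-1-yl]oxy}dimethylsilane | C#C[C@@H](C)[C@H](O[Si](C)(C)C(C)(C)C)c1ccc(OC)c(OC)c1 | intermediate
7 | lithium acetylide of 6 | [Li]C#C[C@@H](C)[C@H](O[Si](C)(C)C(C)(C)C)c1ccc(OC)c(OC)c1 | intermediate
8 | lithium pentacarbonyl{(4R,5S)-5-[(tert-butyldimethylsilyl)oxy]-5-(3,4-dimethoxyphenyl)-4-methyl-1-oxidopent-2-yn-1-ylidene}chromate | [Li+].[O-]C(=[Cr](=C=O)(=C=O)(=C=O)(=C=O)=C=O)C#C[C@@H](C)[C@H](O[Si](C)(C)C(C)(C)C)c1ccc(OC)c(OC)c1 | intermediate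
9 | pentacarbonyl{(4R,5S)-5-[(tert-butyldimethylsilyl)oxy]-5-(3,4-dimethoxyphenyl)-1-methoxy-4-methylpent-2-yn-1-ylidene}chromium(0) | COC(=[Cr](=C=O)(=C=O)(=C=O)(=C=O)=C=O)C#C[C@@H](C)[C@H](O[Si](C)(C)C(C)(C)C)c1ccc(OC)c(OC)c1 | intermediate
10 | C-magnesiated Michael adduct (2-bromomagnesio derivative of 11) | COC(=[Cr](=C=O)(=C=O)(=C=O)(=C=O)=C=O)C([Mg]Br)=C(CC=C)[C@@H](C)[C@H](O[Si](C)(C)C(C)(C)C)c1ccc(OC)c(OC)c1 | intermediate
11 | pentacarbonyl{(2Z,4R,5S)-3-allyl-5-[(tert-butyldimethylsilyl)oxy]-5-(3,4-dimethoxyphenyl)-1-methoxy-4-methylpent-2-en-1-ylidene}chromium(0) | COC(=[Cr](=C=O)(=C=O)(=C=O)(=C=O)=C=O)/C=C(/CC=C)[C@@H](C)[C@H](O[Si](C)(C)C(C)(C)C)c1ccc(OC)c(OC)c1 | intermediate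
12 | acetylene | C#C | starting material
13 | (3E,5Z,7R,8S)-6-allyl-8-[(tert-butyldimethylsilyl)oxy]-8-(3,4-dimethoxyphenyl)-4-methoxy-7-methylocta-1,3,5-trien-1-one (dienylketene, chromium-bound in the flask; ligand shown) | COC(/C=C(/CC=C)[C@@H](C)[C@H](O[Si](C)(C)C(C)(C)C)c1ccc(OC)c(OC)c1)=C/C=C=O | intermediate
14 | (6R)-6-allyl-6-{(1R,2S)-2-[(tert-butyldimethylsilyl)oxy]-2-(3,4-dimethoxyphenyl)-1-methylethyl}-4-methoxycyclohexa-2,4-dien-1-one | C=CC[C@@]1([C@@H](C)[C@H](O[Si](C)(C)C(C)(C)C)c2ccc(OC)c(OC)c2)C=C(OC)C=CC1=O | intermediate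
15 | (5S)-5-allyl-5-{(1R,2S)-2-[(tert-butyldimethylsilyl)oxy]-2-(3,4-dimethoxyphenyl)-1-methylethyl}cyclohex-2-ene-1,4-dione | C=CC[C@@]1([C@@H](C)[C@H](O[Si](C)(C)C(C)(C)C)c2ccc(OC)c(OC)c2)CC(=O)C=CC1=O | intermediate
16 | (4S,6S)-6-allyl-6-{(1R,2S)-2-[(tert-butyldimethylsilyl)oxy]-2-(3,4-dimethoxyphenyl)-1-methylethyl}-4-hydroxycyclohex-2-en-1-one | C=CC[C@@]1([C@@H](C)[C@H](O[Si](C)(C)C(C)(C)C)c2ccc(OC)c(OC)c2)C[C@H](O)C=CC1=O | intermediate
17 | (4S,6S)-6-allyl-6-{(1R,2S)-2-[(tert-butyldimethylsilyl)oxy]-2-(3,4-dimethoxyphenyl)-1-methylethyl}-4-methoxycyclohex-2-en-1-one | C=CC[C@@]1([C@@H](C)[C@H](O[Si](C)(C)C(C)(C)C)c2ccc(OC)c(OC)c2)C[C@H](OC)C=CC1=O | intermediate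
18 | (4S,6S)-6-allyl-6-[(1R,2S)-2-(3,4-dimethoxyphenyl)-2-hydroxy-1-methylethyl]-4-methoxycyclohex-2-en-1-one | C=CC[C@@]1([C@@H](C)[C@H](O)c2ccc(OC)c(OC)c2)C[C@H](OC)C=CC1=O | target

**Summary**

Total step count: 10. Longest linear sequence: 10 steps (from 3,4-dimethoxybenzaldehyde).

Steps most likely to fail:

1. Step 7 (key annulation). Acetylene may insert twice or oligomerise, cyclopentannulation without CO insertion may compete, and facial selectivity of the electrocyclic closure may be lower than the allylic-strain model predicts. Fallback: starting from 11, the alkyne is changed to tributyl(ethynyl)stannane, a mono-metalated acetylene surrogate that should enforce single insertion. The annulation should then give the stannylated (6R)-6-allyl-4-methoxy-3-(tributylstannyl)cyclohexa-2,4-dienone F5 (side chain as in 14). The acidic work-up should cleave the vinyl C–Sn bond and hydrolyse the dienol ether, returning to 15. A C6 epimer, if formed, would be separated at 15 or 16.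

2. Step 6 (allyl Michael addition). The Grignard reagent may attack the carbene carbon and displace methoxide, the acidic propargylic C–H may be deprotonated with loss of configuration, and unselective protonation may give the E isomer (which would cyclopropanate the allyl group). Fallback: starting from 6, n-BuLi and methyl chloroformate give methyl (4R,5S)-5-[(tert-butyldimethylsilyl)oxy]-5-(3,4-dimethoxyphenyl)-4-methylpent-2-ynoate F1. Stereospecific syn-carbocupration with allylcopper and proton quench gives methyl (2Z,4R,5S)-3-allyl-5-[(tert-butyldimethylsilyl)oxy]-5-(3,4-dimethoxyphenyl)-4-methylpent-2-enoate F2, with the ester cis to the branched chain. Saponification (LiOH) gives the (2Z)-acid F3 and oxalyl chloride gives the (2Z)-acid chloride F4. Acylation of K2Cr(CO)5 (from Cr(CO)6 and C8K) with F4 followed by O-methylation with Me3OBF4 returns to 11.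

3. Step 8 (ketone reduction). Catalyst control may be overridden by the quaternary centre so that hydride arrives on the wrong face, or the hindered C1 carbonyl may be reduced as well. Fallback: starting from 15, Luche reduction (NaBH4, CeCl3, MeOH, −78 °C) is substrate-controlled. If it gives mainly the epimeric (4R,6S)-6-allyl-6-{(1R,2S)-2-[(tert-butyldimethylsilyl)oxy]-2-(3,4-dimethoxyphenyl)-1-methylethyl}-4-hydroxycyclohex-2-en-1-one F6, Mitsunobu inversion (4-nitrobenzoic acid, PPh3, DIAD) gives the (4S)-4-nitrobenzoate F7. Methanolysis (K2CO3, MeOH, 0 °C) returns to 16.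

**Further compounds**

F1 | step 6 | methyl (4R,5S)-5-[(tert-butyldimethylsilyl)oxy]-5-(3,4-dimethoxyphenyl)-4-methylpent-2-ynoate | COC(=O)C#C[C@@H](C)[C@H](O[Si](C)(C)C(C)(C)C)c1ccc(OC)c(OC)c1
F2 | step 6 | methyl (2Z,4R,5S)-3-allyl-5-[(tert-butyldimethylsilyl)oxy]-5-(3,4-dimethoxyphenyl)-4-methylpent-2-enoate | COC(=O)/C=C(/CC=C)[C@@H](C)[C@H](O[Si](C)(C)C(C)(C)C)c1ccc(OC)c(OC)c1
F3 | step 6 | (2Z,4R,5S)-3-allyl-5-[(tert-butyldimethylsilyl)oxy]-5-(3,4-dimethoxyphenyl)-4-methylpent-2-enoic acid | OC(=O)/C=C(/CC=C)[C@@H](C)[C@H](O[Si](C)(C)C(C)(C)C)c1ccc(OC)c(OC)c1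
F4 | step 6 | (2Z,4R,5S)-3-allyl-5-[(tert-butyldimethylsilyl)oxy]-5-(3,4-dimethoxyphenyl)-4-methylpent-2-enoyl chloride | ClC(=O)/C=C(/CC=C)[C@@H](C)[C@H](O[Si](C)(C)C(C)(C)C)c1ccc(OC)c(OC)c1
F5 | step 7 | (6R)-6-allyl-6-{(1R,2S)-2-[(tert-butyldimethylsilyl)oxy]-2-(3,4-dimethoxyphenyl)-1-methylethyl}-4-methoxy-3-(tributylstannyl)cyclohexa-2,4-dien-1-one | C=CC[C@@]1([C@@H](C)[C@H](O[Si](C)(C)C(C)(C)C)c2ccc(OC)c(OC)c2)C=C(OC)C([Sn](CCCC)(CCCC)CCCC)=CC1=O
F6 | step 8 | (4R,6S)-6-allyl-6-{(1R,2S)-2-[(tert-butyldimethylsilyl)oxy]-2-(3,4-dimethoxyphenyl)-1-methylethyl}-4-hydroxycyclohex-2-en-1-one | C=CC[C@@]1([C@@H](C)[C@H](O[Si](C)(C)C(C)(C)C)c2ccc(OC)c(OC)c2)C[C@@H](O)C=CC1=O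
F7 | step 8 | (1S,5S)-5-allyl-5-{(1R,2S)-2-[(tert-butyldimethylsilyl)oxy]-2-(3,4-dimethoxyphenyl)-1-methylethyl}-4-oxocyclohex-2-en-1-yl 4-nitrobenzoate | C=CC[C@@]1([C@@H](C)[C@H](O[Si](C)(C)C(C)(C)C)c2ccc(OC)c(OC)c2)C[C@H](OC(=O)c2ccc(cc2)[N+](=O)[O-])C=CC1=O
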